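The rate constants were chosen freely; the flask was simulated.

Time is the same in each set-up below, 2.0 min, the tank's mean residence time included; the way it is spent differs.

in all of them: Q 0.0250 mM

| run | D | L | remark | time |
|---|---|---|---|---|
| eta | 0.50 mM | 0.475 mM | one stirred flow tank at steady state, fed with the mixture as stated, mean residence time 2.0 min |  |
| theta | 0.50 mM | 0.475 mM (fed, over 1.60 min) | a stirred flask in which L is dosed at a steady rate over 1.60 min without added volume, worked up at 2.0 min | 2.0 min |
| gamma | 0.50 mM (fed, over 1.60 min) | 0.475 mM | a stirred flask in which D is dosed at a steady rate over 1.60 min without added volume, worked up at 2.0 min | 2.0 min |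
| beta | 0.50 mM | 0.475 mM | a closed flask charged with all of it at once and left for 2.0 min | 2.0 min |

    D.L → Z (k1 = 0.108 s⁻¹)
    D + L → D.L (k2 = 568 L mol⁻¹ s⁻¹)
    D.L → E (k3 = 0.0245 s⁻¹)
    D + Q → D.Q (k4 = 1920 L mol⁻¹ s⁻¹)

- the set-up with the highest amount of Z at the outlet or at the end, in percent of the D put in ("none" if the first two lie within 2 percentage points) (eta / theta / gamma / beta / none)
- amount of Z at the outlet or at the end, in percent of the D put in, eta
- amount of Z at the outlet or at the end, in percent of the D put in, theta
- amount of Z at the outlet or at the end, in percent of the D put in, gamma
- amount of Z at the outlet or at the end, in percent of the D put in, beta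

- the stated concentrations are those of everything mixed, before any reaction; amounts are the same in each set-up
- the feed brings no volume worth counting
- run time (theta): 2.0 min

In the closed flask beta, each given number carries a different weight. Q comes first: its charge is 5.00 % of D, and at the charged [D] its life is 1.04 s, far shorter than the run, so an error in its rate constant moves the yield little. D.L has a life of 7.55 s, also shorter than the run, and its two exits count through their share, the selectivity towards Z of 81.5 %, which passes any error straight into the yield.

The coupling and the loss to Q each take one D, and the 0.50 mM of D equals 0.475 mM of L plus 0.0250 mM of Q, so [D] stays equal to [L] plus [Q]; where [Q] has fallen away, [D] equals [L] and the coupling rate goes with [L] squared. [L] therefore sets the order: second, not pseudo-first-order. Complete coupling of the charged L, with that share going to Z, gives a ceiling of 77.4 % of the D put in. At 0.5 of its value the coupling constant costs 2.2 percentage points in this reckoning.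

Only now the number: the coupling time, the reciprocal of the coupling constant times the charge of L, in which equal [D] and [L] fall to half, is 3.71 s. Reckoned with [D] equal to [L] from the start, [L] after 2.0 min is the charge divided by one plus the time over 3.71 s, which is 0.0142 mM, so beta should reach 75.1 %. This reckoning stops at beta.

The forecast names beta as best, with 61.2 % for eta, 70 % for theta, 69.9 % for gamma and 75 % for beta, since “the all-at-once flask gives the most time at high concentration”. The simulation gives 61.2 %, 69.9 %, 69.8 % and 75.0 % in that order, with beta ahead.

In beta, the run spans 32.3 coupling times, and the flask reads 77.2 % at 20.0 min, beside the ceiling of 77.4 %. In the tank eta, the same coupling time, set into the balance of feed against reaction with [D] taken equal to [L], gives a steady [L] of 0.0765 mM; the reading there is 0.0759 mM, more than the 0.0142 mM reckoned for beta at its end, and Z at the outlet of eta is 61.2 %.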